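**Retrosynthetic overview**
1. The target comes from a late C8–O acylation with a silyl-protected (E)-4-hydroxy-3-methylbut-2-enoic acid and α-methylenation of a trans-fused 12,6-lactone.
2. The lactone comes from C7 alkylation and C6 reduction of a 10-membered dienone that carries only the C8 stereocentre.
3. The dienone comes from a 4→10 ring expansion of a meso 1-alkenyl-3-silyloxycyclobutanol: Pd cleaves one enantiotopic cyclobutane C–C bond (sets C8) and joins C9 to the Z-vinyl bromide carbon C10.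
4. The cyclobutanol comes from 3-silyloxycyclobutanone and a C7 bromo-enyne; both trisubstituted olefins are set by hydroxyl-directed trans-hydroalumination of propargylic alcohols.
5. Ring order: cyclobutane (bought) → 10-membered carbocycle → γ-lactone.

Assumptions: compounds 8 and 27 are bought as their silyl ethers; the ligand in step 8 and the CBS catalyst in step 10 are used in whichever enantiomeric form gives the configuration drawn; germacrane numbering (ring C1–C10, lactone C11–C13, C14 methyl, C15 CH2O) is used in the names of 16–32; TBS = tert-butyldimethylsilyl, TBDPS = tert-butyldiphenylsilyl.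

Step 1
Reactants: 1 but-2-yn-1-ol
Product: 3 (Z)-3-bromobut-2-en-1-ol, via cyclic vinylalanate 2 (not isolated)
Conditions: Red-Al, THF, 0 °C to rt; then NBS, −78 °C; Rochelle salt work-up
Reagents that add atoms: N-bromosuccinimide, O=C1CCC(=O)N1Br
Why: Alkoxide-directed trans-hydroalumination puts Al on C3 cis to the CH2O group and bromodealumination retains it, which fixes the later ring-cis C1=C10 geometry.

Step 2
Reactants: 3 (Z)-3-bromobut-2-en-1-ol
Product: 4 (Z)-1,3-dibromobut-2-ene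
Conditions: CBr4, PPh3, CH2Cl2, 0 °C
Reagents that add atoms: tetrabromomethane, BrC(Br)(Br)Br
Why: Appel bromination of a primary allylic alcohol under neutral conditions leaves the vinyl bromide and the olefin geometry untouched.

Step 3
Reactants: 4 (Z)-1,3-dibromobut-2-ene; 5 3-bromoprop-1-yne
Product: 7 (Z)-6-bromohept-5-en-1-yne, via allenylmagnesium bromide 6 (not isolated)
Conditions: 5, Mg, HgCl2 (cat.), Et2O, 0 °C; then 4, −20 °C to rt
Reagents that add atoms: none
Why: The allenyl Grignard reacts through its γ-carbon in an SN2 alkylation of the primary allylic bromide to give the terminal alkyne, while the vinyl bromide is inert.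

Step 4
Reactants: 7 (Z)-6-bromohept-5-en-1-yne; 8 3-(TBSO)cyclobutan-1-one
Product: 10 cis-1-[(Z)-6-bromohept-5-en-1-yn-1-yl]-3-(TBSO)cyclobutan-1-ol, via lithium acetylide 9 (not isolated)
Conditions: n-BuLi (1.0 equiv), THF, −78 °C; then 8, −78 °C; H2O
Reagents that add atoms: none
Why: Acetylide 1,2-addition to the strained ketone occurs anti to the 3-silyloxy group, giving the achiral cis (OH/OTBS) carbinol; the minor trans isomer is removed by chromatography.

Step 5
Reactants: 10 cis-1-[(Z)-6-bromohept-5-en-1-yn-1-yl]-3-(TBSO)cyclobutan-1-ol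
Product: 12 cis-1-[(1Z,5Z)-6-bromo-2-iodohepta-1,5-dien-1-yl]-3-(TBSO)cyclobutan-1-ol, via spiro vinylalanate 11 (not isolated)
Conditions: Red-Al, THF, 0 °C to rt; then I2, −78 °C; Rochelle salt work-up
Reagents that add atoms: iodine, II
Why: Hydroxyl-directed trans-hydroalumination/iodination (Corey–Denmark type) delivers H to C5 and I to C4 cis to the carbinol carbon, which sets the ring-trans C4=C5 geometry.

Step 6
Reactants: 12 cis-1-[(1Z,5Z)-6-bromo-2-iodohepta-1,5-dien-1-yl]-3-(TBSO)cyclobutan-1-ol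
Product: 14 cis-1-[(1Z,5Z)-6-bromo-2-(hydroxymethyl)hepta-1,5-dien-1-yl]-3-(TBSO)cyclobutan-1-ol, via alkenylmagnesium chloride 13 (not isolated)
Conditions: i-PrMgCl·LiCl (2.2 equiv), THF, −20 °C; then (CH2O)n, −20 °C to rt; H2O
Reagents that add atoms: formaldehyde (from paraformaldehyde), C=O
Why: Knochel iodine–magnesium exchange is selective for the vinyl iodide over the vinyl bromide and proceeds with retention, and the chelated alkenyl Grignard adds to formaldehyde to install C15.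

Step 7
Reactants: 14 cis-1-[(1Z,5Z)-6-bromo-2-(hydroxymethyl)hepta-1,5-dien-1-yl]-3-(TBSO)cyclobutan-1-ol
Product: 15 cis-1-[(1Z,5Z)-6-bromo-2-(TBDPSO-methyl)hepta-1,5-dien-1-yl]-3-(TBSO)cyclobutan-1-ol
Conditions: TBDPSCl, imidazole, CH2Cl2, 0 °C
Reagents that add atoms: tert-butyl(chloro)diphenylsilane, CC(C)(C)[Si](Cl)(c1ccccc1)c1ccccc1
Why: Silylation is selective for the primary allylic alcohol, leaving the hindered tertiary cyclobutanol free for the next step.

Step 8
Reactants: 15 cis-1-[(1Z,5Z)-6-bromo-2-(TBDPSO-methyl)hepta-1,5-dien-1-yl]-3-(TBSO)cyclobutan-1-ol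
Product: 16 (2Z,6Z,9S)-9-(TBSO)-3-(TBDPSO-methyl)-7-methylcyclodeca-2,6-dien-1-one
Conditions: Pd(OAc)2 (10 mol %), chiral ferrocenyl P,N ligand of the PPFA type (20 mol %), Cs2CO3 (2 equiv), toluene, 50 °C, syringe-pump addition to 2 mM
Reagents that add atoms: none
Why: Proposed new method: an intramolecular, enantioselective ring-expanding alkenylation in which Pd(0) adds to the Z-vinyl bromide, the tertiary alkoxide binds Pd, the chiral ligand selects one of the two enantiotopic cyclobutane C–C bonds for β-carbon elimination (this sets C8), and C(sp2)–C(sp3) reductive elimination from the 11-membered palladacycle closes the 10-membered ring with retention of both olefin geometries, the roughly 26 kcal/mol of cyclobutane strain paying for the medium ring; the closest known reaction is the intermolecular Pd-catalysed enantioselective ring-opening arylation and vinylation of tert-cyclobutanols via β-carbon elimination, which has not been shown intramolecularly for medium-ring formation.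

Step 9
Reactants: 16 (2Z,6Z,9S)-9-(TBSO)-3-(TBDPSO-methyl)-7-methylcyclodeca-2,6-dien-1-one; 17 methyl bromoacetate
Product: 19 methyl 6-oxo-8α-(TBSO)-15-(TBDPSO)-13-norgermacra-1(10),4-dien-12-oate (7α-H), via lithium enolate 18 (not isolated)
Conditions: LiHMDS, THF, −78 °C; then 17, DMPU, −78 to −50 °C
Reagents that add atoms: none
Why: Kinetic α'-deprotonation of the enone and enolate alkylation anti to the neighbouring OTBS group (1,2-induction in a medium-ring enolate) sets C7 trans to O8.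

Step 10
Reactants: 19 methyl 6-oxo-8α-(TBSO)-15-(TBDPSO)-13-norgermacra-1(10),4-dien-12-oate
Product: 21 8α-(TBSO)-15-(TBDPSO)-13-norgermacra-1(10),4-dien-12,6α-olide, via hydroxy ester 20 (not isolated)
Conditions: (R)-Me-CBS (20 mol %), catecholborane, toluene, −78 °C; then PPTS, toluene, 60 °C
Reagents that add atoms: none
Why: Corey–Bakshi–Shibata reduction of the enone gives reagent-controlled 1,2-hydride delivery to set the 6α-alcohol, which lactonises onto the γ-ester to the trans-fused lactone.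

Step 11
Reactants: 21 8α-(TBSO)-15-(TBDPSO)-13-norgermacra-1(10),4-dien-12,6α-olide
Product: 25 8α-(TBSO)-15-(TBDPSO)germacra-1(10),4,11(13)-trien-12,6α-olide, via lithium enolate 22 (not isolated), via Mannich base 23 (not isolated), via methiodide 24 (not isolated)
Conditions: LiHMDS, THF, −78 °C; CH2=NMe2+ I−, −78 to 0 °C; then MeI, MeOH, rt; then aq. NaHCO3, CH2Cl2
Reagents that add atoms: N,N-dimethylmethyleneiminium iodide (Eschenmoser's salt), C=[N+](C)C.[I-]
Why: Eschenmoser α-methylenation (Mannich reaction, N-quaternisation, Hofmann-type elimination) is the standard way to install the exocyclic methylene of a γ-lactone and touches no stereocentre.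

Step 12
Reactants: 25 8α-(TBSO)-15-(TBDPSO)germacra-1(10),4,11(13)-trien-12,6α-olide
Product: 26 8α-hydroxy-15-(TBDPSO)germacra-1(10),4,11(13)-trien-12,6α-olide
Conditions: HF·pyridine, pyridine, THF, 0 °C
Reagents that add atoms: none
Why: Buffered HF cleaves the secondary TBS ether much faster than the primary TBDPS ether and leaves the α-methylene lactone intact.

Step 13
Reactants: 27 tert-butyl(prop-2-yn-1-yloxy)diphenylsilane
Product: 30 (E)-4-(TBDPSO)-3-methylbut-2-enoic acid, via alkenylalane 28 (not isolated), via lithium alanate 29 (not isolated)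
Conditions: Me3Al (2 equiv), Cp2ZrCl2 (0.25 equiv), CH2Cl2, 0 °C to rt; then n-BuLi, THF, −78 °C; then CO2, −78 °C to rt; 1 M HCl
Reagents that add atoms: trimethylaluminium, C[Al](C)C; carbon dioxide, O=C=O
Why: Negishi Zr-catalysed carboalumination adds Me and Al syn across the alkyne (Me to the internal carbon), and carboxylation of the derived alanate with retention gives the E acid with CO2H cis to the methyl group.

Step 14
Reactants: 26 8α-hydroxy-15-(TBDPSO)germacra-1(10),4,11(13)-trien-12,6α-olide; 30 (E)-4-(TBDPSO)-3-methylbut-2-enoic acid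
Product: 31 8α-[(E)-4-(TBDPSO)-3-methylbut-2-enoyloxy]-15-(TBDPSO)germacra-1(10),4,11(13)-trien-12,6α-olide
Conditions: EDC·HCl, DMAP, CH2Cl2, 0 °C to rt
Reagents that add atoms: none
Why: Steglich esterification acylates the secondary alcohol with retention at C8 under conditions the α-methylene lactone tolerates.

Step 15
Reactants: 31 8α-[(E)-4-(TBDPSO)-3-methylbut-2-enoyloxy]-15-(TBDPSO)germacra-1(10),4,11(13)-trien-12,6α-olide
Product: 32 CNP0233978.1
Conditions: HF·pyridine, THF, rt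
Reagents that add atoms: none
Why: Fluoride-mediated desilylation removes both primary TBDPS ethers without base, so the two esters and the Michael-acceptor lactone survive.

**Compound list**
1 | but-2-yn-1-ol | CC#CCO | starting material
2 | sodium 2,2-bis(2-methoxyethoxy)-3-methyl-2,5-dihydro-1,2-oxaaluminol-2-uide (cyclic vinylalanate) | CC1=CCO[Al-]1(OCCOC)OCCOC.[Na+] | intermediate
3 | (Z)-3-bromobut-2-en-1-ol | OC/C=C(/C)Br | intermediate
4 | (Z)-1,3-dibromobut-2-ene | BrC/C=C(/C)Br | intermediate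
5 | 3-bromoprop-1-yne (propargyl bromide) | C#CCBr | starting material
6 | allenylmagnesium bromide | C=C=C[Mg]Br | intermediate
7 | (Z)-6-bromohept-5-en-1-yne | C#CCC/C=C(/C)Br | intermediate
8 | 3-[(tert-butyldimethylsilyl)oxy]cyclobutan-1-one | O=C1CC(O[Si](C)(C)C(C)(C)C)C1 | starting material
9 | [(Z)-6-bromohept-5-en-1-yn-1-yl]lithium | [Li]C#CCC/C=C(/C)Br | intermediate
10 | cis-1-[(Z)-6-bromohept-5-en-1-yn-1-yl]-3-(TBSO)cyclobutan-1-ol (OH and OTBS cis, achiral) | O[C@@]1(C#CCC/C=C(/C)Br)C[C@@H](O[Si](C)(C)C(C)(C)C)C1 | intermediate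
11 | spiro cyclic vinylalanate of 10 (sodium salt; Al on C4, H on C5) | COCCO[Al-]1(OCCOC)O[C@@]2(C=C1CC/C=C(/C)Br)C[C@@H](O[Si](C)(C)C(C)(C)C)C2.[Na+] | intermediate
12 | cis-1-[(1Z,5Z)-6-bromo-2-iodohepta-1,5-dien-1-yl]-3-(TBSO)cyclobutan-1-ol | O[C@@]1(/C=C(\I)CC/C=C(/C)Br)C[C@@H](O[Si](C)(C)C(C)(C)C)C1 | intermediate
13 | chloromagnesium alkoxide / alkenylmagnesium chloride derived from 12 | Cl[Mg]O[C@@]1(/C=C(\[Mg]Cl)CC/C=C(/C)Br)C[C@@H](O[Si](C)(C)C(C)(C)C)C1 | intermediate
14 | cis-1-[(1Z,5Z)-6-bromo-2-(hydroxymethyl)hepta-1,5-dien-1-yl]-3-(TBSO)cyclobutan-1-ol | O[C@@]1(/C=C(\CO)CC/C=C(/C)Br)C[C@@H](O[Si](C)(C)C(C)(C)C)C1 | intermediate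
15 | cis-1-[(1Z,5Z)-6-bromo-2-{[(tert-butyldiphenylsilyl)oxy]methyl}hepta-1,5-dien-1-yl]-3-(TBSO)cyclobutan-1-ol | O[C@@]1(/C=C(\CO[Si](c2ccccc2)(c2ccccc2)C(C)(C)C)CC/C=C(/C)Br)C[C@@H](O[Si](C)(C)C(C)(C)C)C1 | intermediate
16 | (2Z,6Z,9S)-9-(TBSO)-3-(TBDPSO-methyl)-7-methylcyclodeca-2,6-dien-1-one (C2=C3 ring-trans, C6=C7 ring-cis; germacrane C6 ketone, 8α-OTBS) | O=C1/C=C(\CO[Si](c2ccccc2)(c2ccccc2)C(C)(C)C)CC/C=C(/C)C[C@H](O[Si](C)(C)C(C)(C)C)C1 | intermediate
17 | methyl bromoacetate | COC(=O)CBr | starting material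
18 | lithium enolate of 16 (C6–OLi, C6=C7) | [Li]OC=1/C=C(\CO[Si](c2ccccc2)(c2ccccc2)C(C)(C)C)CC/C=C(/C)C[C@H](O[Si](C)(C)C(C)(C)C)C=1 | intermediate
19 | methyl 6-oxo-8α-(TBSO)-15-(TBDPSO)-13-norgermacra-1(10),4-dien-12-oate (7α-H) | O=C1/C=C(\CO[Si](c2ccccc2)(c2ccccc2)C(C)(C)C)CC/C=C(/C)C[C@H](O[Si](C)(C)C(C)(C)C)[C@H]1CC(=O)OC | intermediate
20 | methyl 6α-hydroxy-8α-(TBSO)-15-(TBDPSO)-13-norgermacra-1(10),4-dien-12-oate (7α-H) | COC(=O)C[C@H]1[C@H](O)/C=C(\CO[Si](c2ccccc2)(c2ccccc2)C(C)(C)C)CC/C=C(/C)C[C@@H]1O[Si](C)(C)C(C)(C)C | intermediate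
21 | 8α-(TBSO)-15-(TBDPSO)-13-norgermacra-1(10),4-dien-12,6α-olide (trans-fused, 7α-H) | C1C(=O)O[C@@H]2/C=C(\CO[Si](c3ccccc3)(c3ccccc3)C(C)(C)C)CC/C=C(/C)C[C@H](O[Si](C)(C)C(C)(C)C)[C@@H]12 | intermediate
22 | lithium enolate of lactone 21 | C1=C(O[Li])O[C@@H]2/C=C(\CO[Si](c3ccccc3)(c3ccccc3)C(C)(C)C)CC/C=C(/C)C[C@H](O[Si](C)(C)C(C)(C)C)[C@@H]12 | intermediate
23 | 11-[(dimethylamino)methyl] derivative of 21 (Mannich base, C11 epimers) | CN(C)CC1C(=O)O[C@@H]2/C=C(\CO[Si](c3ccccc3)(c3ccccc3)C(C)(C)C)CC/C=C(/C)C[C@H](O[Si](C)(C)C(C)(C)C)[C@@H]12 | intermediate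
24 | trimethylammonium iodide of 23 (methiodide) | C[N+](C)(C)CC1C(=O)O[C@@H]2/C=C(\CO[Si](c3ccccc3)(c3ccccc3)C(C)(C)C)CC/C=C(/C)C[C@H](O[Si](C)(C)C(C)(C)C)[C@@H]12.[I-] | intermediate
25 | 8α-(TBSO)-15-(TBDPSO)germacra-1(10),4,11(13)-trien-12,6α-olide | C=C1C(=O)O[C@@H]2/C=C(\CO[Si](c3ccccc3)(c3ccccc3)C(C)(C)C)CC/C=C(/C)C[C@H](O[Si](C)(C)C(C)(C)C)[C@@H]12 | intermediate
26 | 8α-hydroxy-15-(TBDPSO)germacra-1(10),4,11(13)-trien-12,6α-olide | C=C1C(=O)O[C@@H]2/C=C(\CO[Si](c3ccccc3)(c3ccccc3)C(C)(C)C)CC/C=C(/C)C[C@H](O)[C@@H]12 | intermediate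
27 | tert-butyl(prop-2-yn-1-yloxy)diphenylsilane | C#CCO[Si](c1ccccc1)(c1ccccc1)C(C)(C)C | starting material
28 | (E)-[3-(TBDPSO)-2-methylprop-1-en-1-yl]dimethylalane | C[Al](C)/C=C(\C)CO[Si](c1ccccc1)(c1ccccc1)C(C)(C)C | intermediate
29 | lithium butyl(dimethyl)[(E)-3-(TBDPSO)-2-methylprop-1-en-1-yl]aluminate | CCCC[Al-](C)(C)/C=C(\C)CO[Si](c1ccccc1)(c1ccccc1)C(C)(C)C.[Li+] | intermediate
30 | (E)-4-[(tert-butyldiphenylsilyl)oxy]-3-methylbut-2-enoic acid | OC(=O)/C=C(\C)CO[Si](c1ccccc1)(c1ccccc1)C(C)(C)C | intermediate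
31 | bis-TBDPS ether of the target (15-O and 4'-O silylated) | C=C1C(=O)O[C@@H]2/C=C(\CO[Si](c3ccccc3)(c3ccccc3)C(C)(C)C)CC/C=C(/C)C[C@H](OC(=O)/C=C(\C)CO[Si](c3ccccc3)(c3ccccc3)C(C)(C)C)[C@@H]12 | intermediate
32 | CNP0233978.1: 15-hydroxy-8α-[(E)-4-hydroxy-3-methylbut-2-enoyloxy]germacra-1(10),4,11(13)-trien-12,6α-olide (6R,7R,8S; 1(10)-cis, 4,5-trans ring olefins) | C=C1C(=O)O[C@@H]2/C=C(\CO)CC/C=C(/C)C[C@H](OC(=O)/C=C(\C)CO)[C@@H]12 | target

**Totals**
Total step count: 15. Longest linear sequence: 14 (steps 1–12, 14, 15); step 13 is a one-step branch.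

**Three steps most likely to fail**

Step 8 (the proposed new ring expansion). The 11-membered palladacycle may prefer β-hydride or β-silyloxy elimination, or intermolecular coupling, over reductive elimination. Fallback, from 15 back to 16, known chemistry only: bromine–lithium exchange and protonation (t-BuLi, 3 equiv, THF, −78 °C; MeOH) removes the bromine to give cis-3-(TBSO)-1-[(1Z,5E)-2-(TBDPSO-methyl)hepta-1,5-dien-1-yl]cyclobutan-1-ol F1. F1 is then submitted to the known intermolecular Pd-catalysed enantioselective ring-opening vinylation of tert-cyclobutanols (Pd(OAc)2, the same chiral P,N ligand, Cs2CO3, toluene, 50 °C) with 2-bromopropene, which sets the same silyloxy stereocentre and gives the open-chain ketone (S,3Z,7E)-10-methyl-9-(TBSO)-4-(TBDPSO-methyl)undeca-3,7,10-trien-2-one-type dienyl ketone F2. Ring-closing metathesis of F2 (Grubbs II, CH2Cl2, reflux, 1 mM, loss of propene) then forms the ring-cis C1=C10 olefin and delivers 16.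

Step 9 (C7 alkylation). The facial selectivity on the 10-membered enolate is not secured, and warming invites β-elimination of the silyl ether. Fallback, from 16 back to 19: aldol condensation of the lithium enolate of 16 with methyl glyoxylate followed by dehydration (MsCl, Et3N, then DBU) gives the exocyclic alkylidene keto ester methyl 2-[6-oxo-8α-(TBSO)-15-(TBDPSO)-11,12,13-trinorgermacra-1(10),4-dien-7-ylidene]acetate F3 (E/Z mixture). Chemoselective conjugate reduction of F3 with Stryker's reagent and kinetic protonation of the resulting enolate then gives 19. Because a proton, not the carbon electrophile, now enters from the preferred face, a facial bias that spoils the alkylation works in favour of the wanted C7 epimer here.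

Step 10 (C6 reduction). The α-branched C7 may override the CBS catalyst and give the 6β-alcohol. Fallback, from 19 back to 21: substrate-controlled Luche reduction (NaBH4, CeCl3, MeOH, −78 °C) gives methyl 6β-hydroxy-8α-(TBSO)-15-(TBDPSO)-13-norgermacra-1(10),4-dien-12-oate F4. Saponification (LiOH, THF/H2O) gives the 6β-hydroxy acid F5, and Mitsunobu lactonisation of F5 (PPh3, DIAD, THF, 0 °C) closes the lactone with inversion at C6 to give 21.

**Further compounds**
F1 | step 8 | cis-3-(TBSO)-1-[(1Z,5E)-2-(TBDPSO-methyl)hepta-1,5-dien-1-yl]cyclobutan-1-ol | O[C@@]1(/C=C(\CO[Si](c2ccccc2)(c2ccccc2)C(C)(C)C)CC/C=C/C)C[C@@H](O[Si](C)(C)C(C)(C)C)C1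
F2 | step 8 | open-chain ketone from ring-opening vinylation of F1 with 2-bromopropene (isopropenyl on C9, (S)-silyloxy carbon, E-propenyl terminus) | C=C(C)C[C@H](O[Si](C)(C)C(C)(C)C)CC(=O)/C=C(\CO[Si](c1ccccc1)(c1ccccc1)C(C)(C)C)CC/C=C/C
F3 | step 9 | methyl 2-[6-oxo-8α-(TBSO)-15-(TBDPSO)-11,12,13-trinorgermacra-1(10),4-dien-7-ylidene]acetate (E/Z mixture) | O=C1/C=C(\CO[Si](c2ccccc2)(c2ccccc2)C(C)(C)C)CC/C=C(/C)C[C@H](O[Si](C)(C)C(C)(C)C)C1=CC(=O)OC
F4 | step 10 | methyl 6β-hydroxy-8α-(TBSO)-15-(TBDPSO)-13-norgermacra-1(10),4-dien-12-oate | COC(=O)C[C@H]1[C@@H](O)/C=C(\CO[Si](c2ccccc2)(c2ccccc2)C(C)(C)C)CC/C=C(/C)C[C@@H]1O[Si](C)(C)C(C)(C)C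
F5 | step 10 | 6β-hydroxy-8α-(TBSO)-15-(TBDPSO)-13-norgermacra-1(10),4-dien-12-oic acid | OC(=O)C[C@H]1[C@@H](O)/C=C(\CO[Si](c2ccccc2)(c2ccccc2)C(C)(C)C)CC/C=C(/C)C[C@@H]1O[Si](C)(C)C(C)(C)C
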